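**Retrosynthetic overview**
- Feature: kumbicin C carries two identical N–H indol-3-yl groups on C5 and C8 of a 2,2-dimethyl-2H-chromene (O1, C2, C3=C4, C4a, C5–C8, C8a). They sit para to each other on a hexasubstituted benzene ring, and each indole C3/C2 pair maps onto the CH2–CHO carbons of an arylacetaldehyde arm.
- Key disconnection: a twofold retro-Fischer step opens both pyrrole rings (C3–C3a and N1–C2 of each indole). It leads to the 5,8-bis(2-oxoethyl)chromene with C6–OH masked as its MOM ether, plus two phenylhydrazines, so no hindered aryl–indole bond is made by coupling.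
- The dialdehyde comes from the 5,8-bis(2-hydroxyethyl) diol. Its arms are attached by two rounds of directed ortho-metalation and ethylene oxide opening (C8 between O1 and OMe, then C5 next to OMOM).
- The chromene comes from 3-methoxy-4-(methoxymethoxy)phenol and prenal, and the phenol comes from vanillin by MOM protection and Baeyer–Villiger oxidation.
- Ring order: benzene ring (from vanillin), pyran ring (step 3), both pyrrole rings together (step 7), MOM removal last.

Key step: step 7

Assumption: rotation about the two aryl–indole bonds is taken as free on the laboratory time scale (the target is drawn without axial descriptors), so the route has no stereochemical element to control.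

Step 1
Reactants: 1 vanillin
Product: 2 3-methoxy-4-(methoxymethoxy)benzaldehyde
Conditions: MOMCl, iPr2NEt, CH2Cl2, 0 °C → rt
Reagents that add atoms: chloromethyl methyl ether (MOMCl), COCCl
Why: Williamson-type O-alkylation of the acidic para-formyl phenol with the reactive alpha-chloro ether installs the acetal that later serves both as protecting group and as ortho-directing group.

Step 2
Reactants: 2 3-methoxy-4-(methoxymethoxy)benzaldehyde
Product: 4 3-methoxy-4-(methoxymethoxy)phenol, via aryl formate 3 (not isolated)
Conditions: mCPBA, CH2Cl2, 0 °C → rt; then K2CO3 (cat.), MeOH, rt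
Reagents that add atoms: meta-chloroperoxybenzoic acid (mCPBA), O=C(OO)c1cccc(Cl)c1
Why: Baeyer–Villiger oxidation (the peracid counterpart of the Dakin reaction, chosen because the phenol is masked) proceeds with migration of the aryl group made electron-rich by its para-alkoxy donor, and base-catalysed methanolysis of formate 3 frees the phenol without touching the acetal.

Step 3
Reactants: 4 3-methoxy-4-(methoxymethoxy)phenol; 5 3-methylbut-2-enal (prenal)
Product: 6 7-methoxy-6-(methoxymethoxy)-2,2-dimethyl-2H-chromene
Conditions: Ti(OEt)4 (0.3 equiv), toluene, reflux, EtOH distilled off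
Reagents that add atoms: none
Why: Titanium-phenoxide-directed ortho-hydroxyalkylation by the enal, dehydration to the ortho-quinone methide and oxa-6π electrocyclization (the established phenol/enal chromenylation) close the pyran ring at the open ortho carbon para to the methoxy group rather than at the carbon squeezed between OH and OMe.

Step 4
Reactants: 6 7-methoxy-6-(methoxymethoxy)-2,2-dimethyl-2H-chromene; 7 ethylene oxide
Product: 9 2-[7-methoxy-6-(methoxymethoxy)-2,2-dimethyl-2H-chromen-8-yl]ethanol, via 8-lithiochromene 8 (not isolated)
Conditions: n-BuLi (1.1 equiv), TMEDA, THF, 0 °C; then 7 (THF solution), −20 °C → rt; H2O quench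
Reagents that add atoms: none
Why: Directed ortho-metalation removes the most acidic ring hydrogen, C8–H flanked by O1 and the C7 methoxy oxygen (the in-between position of a 1,3-dialkoxyarene), the aryllithium opens the epoxide by SN2 attack, and any arm that enters at C5 instead is harmless because both mono-adducts converge on diol 11 in step 5.

Step 5
Reactants: 9 2-[7-methoxy-6-(methoxymethoxy)-2,2-dimethyl-2H-chromen-8-yl]ethanol; 7 ethylene oxide
Product: 11 2,2'-[7-methoxy-6-(methoxymethoxy)-2,2-dimethyl-2H-chromene-5,8-diyl]diethanol, via C5-lithio lithium alkoxide 10 (not isolated)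
Conditions: n-BuLi (2.5 equiv), TMEDA, THF, 0 °C; then 7 (THF solution), −20 °C → rt; H2O quench
Reagents that add atoms: none
Why: Once the first equivalent of base has turned the alcohol into an alkoxide that cannot eliminate, MOM-directed ortho-metalation removes the only remaining ring hydrogen, C5–H, through chelation by the acetal oxygens, and SN2 opening of the epoxide attaches the second arm.

Step 6
Reactants: 11 2,2'-[7-methoxy-6-(methoxymethoxy)-2,2-dimethyl-2H-chromene-5,8-diyl]diethanol
Product: 12 2,2'-[7-methoxy-6-(methoxymethoxy)-2,2-dimethyl-2H-chromene-5,8-diyl]diacetaldehyde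
Conditions: Dess–Martin periodinane (2.4 equiv), CH2Cl2, 0 °C → rt; product used promptly
Reagents that add atoms: none
Why: Dess–Martin oxidation takes both primary alcohols to the aldehyde level under non-aqueous, nearly neutral conditions that leave the chromene alkene, the acetal and the electron-rich ring untouched and give little time for enolization or self-condensation of the arylacetaldehyde arms.

Step 7
Reactants: 12 2,2'-[7-methoxy-6-(methoxymethoxy)-2,2-dimethyl-2H-chromene-5,8-diyl]diacetaldehyde; 13 phenylhydrazine (2.1 equiv)
Product: 15 kumbicin C 6-O-methoxymethyl ether, via bis(phenylhydrazone) 14 (not isolated)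
Conditions: 13 (2.1 equiv), AcOH, rt, 1 h; then 75 °C, argon
Reagents that add atoms: none
Why: This is a Fischer indole synthesis run twice on one substrate: each aldehyde condenses with 13 to a hydrazone arm of 14, which in acetic acid tautomerizes to the ene-hydrazine and undergoes the acid-promoted [3,3]-sigmatropic shift that joins the former aldehyde alpha carbon (future indole C3) to an ortho carbon of the phenyl ring (future C3a). Rearomatization gives an ortho-aminoaryl imine whose aniline nitrogen adds to the iminium carbon in a 5-exo-trig closure (N1–C2), and loss of ammonia from the aminal aromatizes the pyrrole ring; both pyrrole rings close in this same mode and independently, because the arms sit para to each other. The closest known reaction type is the conversion of arylacetaldehyde phenylhydrazones into 3-arylindoles, and twofold Fischer indolizations of bis-hydrazones are likewise established. No stereocenter is formed. Regiochemistry is fixed because each aldehyde has a single alpha carbon and unsubstituted phenylhydrazine has two equivalent ortho positions, while the crowded aryl–C3 bonds already exist in 12. Chemoselectivity requires the chromene C3=C4 bond, the MOM ether and the 3-aryl (not rearranged 2-aryl) pattern to survive, which the weak acid should secure, and O1 locked in the pyran, the C7 methyl ether and the C6 MOM ether leave no free ortho hydroxyl that could divert an arm into a benzofuran.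

Step 8
Reactants: 15 kumbicin C 6-O-methoxymethyl ether
Product: 16 kumbicin C
Conditions: HCl (cat.), MeOH–THF, 40 °C, argon
Reagents that add atoms: none
Why: Acid-catalysed transacetalization cleaves the aryl MOM ether by departure of the phenol, the large excess of methanol should trap the methoxymethyl cation as dimethoxymethane before the indoles can, and the methyl ether, the pyran ring and the indoles should tolerate dilute acid at this temperature.

**Compound list**
1 | vanillin (4-hydroxy-3-methoxybenzaldehyde) | COc1cc(C=O)ccc1O | starting material
2 | 3-methoxy-4-(methoxymethoxy)benzaldehyde | COCOc1ccc(C=O)cc1OC | intermediate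
3 | 3-methoxy-4-(methoxymethoxy)phenyl formate | COCOc1ccc(OC=O)cc1OC | intermediate
4 | 3-methoxy-4-(methoxymethoxy)phenol | COCOc1ccc(O)cc1OC | intermediate
5 | 3-methylbut-2-enal (prenal) | CC(C)=CC=O | starting material
6 | 7-methoxy-6-(methoxymethoxy)-2,2-dimethyl-2H-chromene | COCOc1cc2C=CC(C)(C)Oc2cc1OC | intermediate
7 | ethylene oxide | C1CO1 | starting material
8 | 8-lithio-7-methoxy-6-(methoxymethoxy)-2,2-dimethyl-2H-chromene | COCOc1cc2C=CC(C)(C)Oc2c([Li])c1OC | intermediate
9 | 2-[7-methoxy-6-(methoxymethoxy)-2,2-dimethyl-2H-chromen-8-yl]ethanol | COCOc1cc2C=CC(C)(C)Oc2c(CCO)c1OC | intermediate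
10 | lithium 2-[5-lithio-7-methoxy-6-(methoxymethoxy)-2,2-dimethyl-2H-chromen-8-yl]ethoxide | COCOc1c([Li])c2C=CC(C)(C)Oc2c(CCO[Li])c1OC | intermediate
11 | 2,2'-[7-methoxy-6-(methoxymethoxy)-2,2-dimethyl-2H-chromene-5,8-diyl]diethanol | COCOc1c(CCO)c2C=CC(C)(C)Oc2c(CCO)c1OC | intermediate
12 | 2,2'-[7-methoxy-6-(methoxymethoxy)-2,2-dimethyl-2H-chromene-5,8-diyl]diacetaldehyde | COCOc1c(CC=O)c2C=CC(C)(C)Oc2c(CC=O)c1OC | intermediate
13 | phenylhydrazine | NNc1ccccc1 | starting material
14 | (E,E)-bis(phenylhydrazone) of dialdehyde 12 | COCOc1c(C/C=N/Nc2ccccc2)c2C=CC(C)(C)Oc2c(C/C=N/Nc2ccccc2)c1OC | intermediate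
15 | kumbicin C 6-O-methoxymethyl ether, 5,8-di(1H-indol-3-yl)-7-methoxy-6-(methoxymethoxy)-2,2-dimethyl-2H-chromene | COCOc1c(-c2c[nH]c3ccccc23)c2C=CC(C)(C)Oc2c(-c2c[nH]c3ccccc23)c1OC | intermediate
16 | kumbicin C, 5,8-di(1H-indol-3-yl)-7-methoxy-2,2-dimethyl-2H-chromen-6-ol | COc1c(O)c(-c2c[nH]c3ccccc23)c2c(c1-c1c[nH]c3ccccc13)OC(C)(C)C=C2 | target

**Total step count:** 8
**Longest linear sequence:** 8 steps (1 to 16)

**Steps most likely to fail**

1. Step 7.
   - What may go wrong: early loss of the MOM group in warm acid, followed by closure of the C5 arm onto the freed oxygen.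
   - Protonation of the electron-rich C3=C4 bond may lead to oligomerization.
   - The reaction may stall after the first indolization, or a still unreacted arm may condense with an indole already formed.
   - Fallback: it sets out from 12 and comes back at 15. It builds the same two bonds per indole without acid, by the known palladium-catalysed annulation of ortho-iodoanilines with enolizable aldehydes.
   - Dialdehyde 12 is heated with 2-iodoaniline (2.2 equiv), Pd(OAc)2 (cat.) and DABCO in DMF at 85 °C.
   - Condensation (N1–C2) should give the bis[(E)-2-(2-iodoanilino)vinyl]chromene F1 in the flask.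
   - Zerovalent palladium formed in situ inserts into each carbon–iodine bond, and an intramolecular Heck-type closure onto the enamine carbon (C3–C3a) delivers 15 in a basic medium in which the MOM ether and the chromene are safe.

2. Step 5.
   - What may go wrong: incomplete or misdirected metalation, because the alkoxide forms mixed aggregates with the base.
   - The flanked aryllithium may also open the epoxide sluggishly.
   - Fallback: it sets out from 9 and comes back at 10. It replaces deprotonation by halogen–lithium exchange at a position fixed by phenol-directed iodination.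
   - Methanolic HCl removes the acetal to give 8-(2-hydroxyethyl)-7-methoxy-2,2-dimethyl-2H-chromen-6-ol F2.
   - I2 and NaHCO3 in aqueous THF at 0 °C iodinate the phenolate at its only open ortho carbon, much faster than the alkene reacts. This gives 8-(2-hydroxyethyl)-5-iodo-7-methoxy-2,2-dimethyl-2H-chromen-6-ol F3.
   - MOMCl and K2CO3 in acetone re-protect only the phenol, giving 2-[5-iodo-7-methoxy-6-(methoxymethoxy)-2,2-dimethyl-2H-chromen-8-yl]ethanol F4.
   - n-BuLi (2.2 equiv) in THF at −78 °C deprotonates the alcohol and exchanges iodine for lithium. This generates 10 regiospecifically, and 10 is quenched with 7 as in step 5 to give 11.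

3. Step 8.
   - What may go wrong: the indole C2 or N1 positions may capture the released methoxymethyl cation or formaldehyde equivalents.
   - The most likely form of this is six-membered ring closure between the C6 oxygen-bound CH2 and C2 of the C5 indole.
   - Acid-catalysed addition of methanol across C3=C4 and air oxidation of the freed electron-rich phenol are further risks.
   - Fallback: it sets out from 11 and comes back at 16. It exchanges the acetal, once its directing role is over and before any indole exists, for a group removed under neutral conditions.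
   - Methanolic HCl converts 11 into 5,8-bis(2-hydroxyethyl)-7-methoxy-2,2-dimethyl-2H-chromen-6-ol F5.
   - Allyl bromide and K2CO3 in acetone alkylate only the phenol, giving the 6-allyloxy diol F6.
   - Dess–Martin oxidation gives the 6-allyloxy dialdehyde F7.
   - Phenylhydrazine 13 in acetic acid gives the allyl-series bis(phenylhydrazone) F8 and, on warming, kumbicin C 6-O-allyl ether F9. The allyl ether is inert to acid, so more forcing indolization conditions become available.
   - Pd(PPh3)4 (cat.) with morpholine in THF at rt transfers the allyl group to the amine and releases 16.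

**Further compounds**
F1 | step 7 | 5,8-bis[(E)-2-(2-iodoanilino)vinyl]-7-methoxy-6-(methoxymethoxy)-2,2-dimethyl-2H-chromene | COCOc1c(/C=C/Nc2ccccc2I)c2C=CC(C)(C)Oc2c(/C=C/Nc2ccccc2I)c1OC
F2 | step 5 | 8-(2-hydroxyethyl)-7-methoxy-2,2-dimethyl-2H-chromen-6-ol | Oc1cc2C=CC(C)(C)Oc2c(CCO)c1OC
F3 | step 5 | 8-(2-hydroxyethyl)-5-iodo-7-methoxy-2,2-dimethyl-2H-chromen-6-ol | Oc1c(I)c2C=CC(C)(C)Oc2c(CCO)c1OC
F4 | step 5 | 2-[5-iodo-7-methoxy-6-(methoxymethoxy)-2,2-dimethyl-2H-chromen-8-yl]ethanol | COCOc1c(I)c2C=CC(C)(C)Oc2c(CCO)c1OC
F5 | step 8 | 5,8-bis(2-hydroxyethyl)-7-methoxy-2,2-dimethyl-2H-chromen-6-ol | Oc1c(CCO)c2C=CC(C)(C)Oc2c(CCO)c1OC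
F6 | step 8 | 2,2'-[6-(allyloxy)-7-methoxy-2,2-dimethyl-2H-chromene-5,8-diyl]diethanol | C=CCOc1c(CCO)c2C=CC(C)(C)Oc2c(CCO)c1OC
F7 | step 8 | 2,2'-[6-(allyloxy)-7-methoxy-2,2-dimethyl-2H-chromene-5,8-diyl]diacetaldehyde | C=CCOc1c(CC=O)c2C=CC(C)(C)Oc2c(CC=O)c1OC
F8 | step 8 | (E,E)-bis(phenylhydrazone) of dialdehyde F7 | C=CCOc1c(C/C=N/Nc2ccccc2)c2C=CC(C)(C)Oc2c(C/C=N/Nc2ccccc2)c1OC
F9 | step 8 | kumbicin C 6-O-allyl ether | C=CCOc1c(-c2c[nH]c3ccccc23)c2C=CC(C)(C)Oc2c(-c2c[nH]c3ccccc23)c1OC
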